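## Analysis of the target

Target 24 is a trans-fused hydroazulene of the daucane type: a cyclopentane (C1–C5) and a cycloheptene (C1, C10, C9, C8, C7, C6, C5) share the C1–C5 bond. Labels used throughout: C1 = methyl-bearing ring-fusion carbon, C2 and C3 = cyclopentane methylenes, C4 = isopropyl carbinol carbon, C5 = ring-fusion CH, C6 = carbon carrying the 3,4-dimethoxybenzoate, C7 = methylene, C8=C9 = alkene with the methyl on C8, C10 = carbon carrying the (Z)-2-methylbut-2-enoate; O4, O6 and O10 are the oxygens on C4, C6 and C10; β is the face of the C1 methyl, α the opposite face. There are five stereocentres, 1S, 4R, 5S, 6S and 10R: the C1 methyl is β and the C5 hydrogen α (trans fusion), the C4 hydroxyl is β and its isopropyl α, and both acyloxy groups are α, anti to the angular methyl. C4, C5 and C1 are contiguous and C6 and C10 sit on the two fusion atoms, so every centre has to be set next to fully substituted neighbours. The sensitive groups are the Z-configured unsaturated ester (isomerises to the E ester with base, nucleophilic catalysts or prolonged heat), the allylic C10–O bond next to a quaternary carbon, and the tertiary alcohol β to C6. Any C6 ketone intermediate can therefore eliminate or cleave by retro-aldol reaction, and its C8=C9 bond is β,γ and can move into conjugation. The synthesis is hard because the quaternary C1 is bonded to the stereogenic C10 inside a seven-membered ring, and because two secondary oxygens must carry different acyl groups. The strategy rests on the C1–C10 bond together with the 1,4-relationship of the C8=C9 alkene and the C6 oxygen through C7: this is the pattern left by the [3,3] rearrangement of a cis-divinylcyclopropane (ring C6–C7–C8) that carries an oxygen on C6.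

## Retrosynthetic reasoning

**Esters.** The C10–O acyl bond of 24 is cut first (22 + 23), because the Z ester is the group most easily isomerised and should meet no further reagent. 22 comes from 21 by freeing O10 from a 4-methoxybenzyl ether, and 21 from 19 + 20 by cutting the C6–O acyl bond. In 19 only O6 is a free secondary hydroxyl (O10 is masked, O4 is tertiary), so the two secondary oxygens never have to be told apart by reactivity.

**C6–H.** 19 is traced to ketone 18. An external hydride would attack C6 from the α face, away from the angular methyl, and give the wrong epimer. The forward step must therefore deliver hydride from boron bound to the β hydroxyl on C4, which puts the new hydrogen β and O6 α. This needs the free C4 hydroxyl and the trans fusion to be in place first.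

**C5–H.** 18 is traced to the cyclic silyl enol ether 17, in which one silicon bridges O6 and O4. The C5–H bond has to be made by kinetic protonation. Base equilibration of 18 is excluded because the β,γ-alkene would conjugate and the β-hydroxy ketone would eliminate. The bridge is the control element: O4 is β, so while the ring is intact C6 is drawn toward the β side as C5 pyramidalises, and the proton enters from α. Two independent silyl ethers on O4 and O6 would give no such bias, which is one reason for choosing the bridge.

**Key disconnection.** 17 is opened at C1–C10 and reclosed between C6 and C8 to give the cis-divinylcyclopropane 16. This is the most hindered bond of the skeleton. Cutting it here removes the seven-membered ring and both new stereocentres (C1, C10) at once. The forward rearrangement also produces the C8=C9 alkene with its methyl, the C6 oxygen as an enol ether and the C10 ether. It requires the two alkenyl groups cis on the cyclopropane, the 6S,8R configuration relative to C4, and an E enol ether.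

**Alkoxyvinyl arm.** 16 is traced through the C10–O bond to alkenylboronate 14 and alcohol 15, and 14 through the C10–B bond to alkyne 13. Syn hydroboration fixes the E geometry, the copper coupling runs at ambient temperature so that 16 is not heated before the key step, and the alkyne is inert during the preceding cyclopropanation.

**Cyclopropane.** 13 is cut at C6–C7 and C7–C8 to the tetrasubstituted enol ether 11 and the methylene donor 12. Methylene transfer is stereospecific, so the cis relationship in 13 is the E geometry of 11. The bridge exposes the face of the enol ether that leads to 6S,8R, which is the second reason for choosing it.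

**Enol ether and side chain.** 11 is traced to hydroxy ketone 10 by cutting both O–Si bonds; the enol ether geometry is set on enolisation. 10 comes from 9 and 8 by oxidation-level and protecting-group changes, and 8 is cut at C6–C8 to aldehyde 6 and the propargylic bromide 7. The two carbinol-chain stereocentres of 8 do not matter because both become trigonal.

**Cyclopentene.** 6 is cut at C1=C5 to keto aldehyde 4 (intramolecular aldol condensation), and 4 is the ozonolysis product of 2, the silyl ether of 1. The chiral pool thus supplies C4: the carbinol carbon of 1 becomes C4 with the required spatial arrangement (its descriptor changes from S to R only because ligand priorities change).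

## Alternatives that were turned down

**Alternative 1:** The disconnection is C1–C5, made by a 1,2-shift in a cis-fused decalin. In the forward step, base would generate an alkoxide at C6 while a sulfonate leaves from C5, and C1 would migrate from C6 to C5. One six-membered ring contracts to the cyclopentane and the other expands to the cycloheptanone, giving A1. In its favour, the migration is stereospecific (anti-periplanar), so the trans relationship of C1 and C5 is fixed by the decalin, and C1 comes from a well-established enantioselective annulation. On the ring-fusion centre C5 this plan is stronger than the chosen one, which depends on a kinetic protonation. Against it, A1 has no C8 methyl and no C8=C9 alkene, and C10 is only a masked ketone. A trisubstituted alkene would have to be placed regioselectively between two carbonyl-derived positions, C10 reduced with the right facial sense beside the quaternary carbon, and the C6 and C10 oxygens differentiated. The decalin precursor itself needs a C4/C5/C6 triad with exact anti-periplanar geometry. The chosen strategy gives up the built-in C5 control but delivers the alkene, its methyl, the C10 oxygen and the C6 carbonyl in one step, so it is much shorter.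

**Alternative 2:** The disconnections are C1–CH3 and C5–C6, made in a three-component step on a five-membered enone. In the forward step, copper-catalysed asymmetric conjugate addition of a methylaluminium reagent would form the quaternary C1, and the resulting enolate would be trapped by a Z-configured iodoalkenyl aldehyde to give A2. In its favour, absolute configuration comes from a catalyst, the step is convergent, the Z geometry of the future C8=C9 bond is carried in by a fragment, and C1, C5 and C6 are set together. On convergence and catalytic control it is stronger than the chosen plan, which relays everything from the chiral-pool centre C4. Against it, no ring is closed. The seven-membered ring would have to be formed later at C9–C10, setting C10 in a medium-ring closure with little bias. C4 is a ketone in A2, so the isopropyl group must be added to a hindered, enolisable cyclopentanone whose α-carbon C5 is epimerisable and which carries a β-hydroxyl prone to retro-aldol cleavage. The chosen strategy instead forms the ring and the C1–C10 bond in one stereospecific pericyclic step, with C10 fixed by alkene geometry and not by a late addition.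

**Alternative 3:** The disconnection is C3–C4, closing the cyclopentane last. In the forward step, a divalent samarium reductant would convert a C3 iodide into a nucleophile that adds to a C4 isopropyl ketone on a fully built cycloheptene, giving A3. In its favour, A3 is only protecting-group and acylation steps away from 24, its two secondary oxygens already carry orthogonal groups, and no base-sensitive β-hydroxy ketone is ever handled. On endgame length and protecting-group logic it is stronger than the chosen plan. Against it, the key step solves none of the hard problems: the seven-membered ring, the quaternary C1 next to C10, the C5/C6 pair and the C8=C9 alkene must all exist in the precursor. The C4 configuration would depend on the facial course of an addition to a ketone flanked by an epimerisable C5 and a β-alkoxy group. The chosen strategy spends its key step on exactly the part that this alternative leaves open.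

Key step: step 11

Assumptions on the chemistry: 1 is used as the (S) enantiomer in high enantiomeric purity (enriched material would be upgraded before step 1). Racemic 7 is used as purchased; its stereocentre is erased in step 7.

## Route

Step 1
Reactants: 1 (S)-terpinen-4-ol
Product: 2 (S)-triethyl{[4-methyl-1-(propan-2-yl)cyclohex-3-en-1-yl]oxy}silane
Conditions: Et3SiOTf, 2,6-lutidine, CH2Cl2, −78 → 0 °C
Reagents that add atoms: triethylsilyl trifluoromethanesulfonate, CC[Si](CC)(CC)OS(=O)(=O)C(F)(F)F
Why: Silylation of a hindered tertiary alcohol with a silyl triflate and a hindered pyridine base; the ether protects the later β-oxygenated aldehyde from retro-aldol cleavage and dehydration, and the stereocentre is untouched.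

Step 2
Reactants: 2 (S)-triethyl{[4-methyl-1-(propan-2-yl)cyclohex-3-en-1-yl]oxy}silane
Product: 4 (3S)-6-oxo-3-(propan-2-yl)-3-[(triethylsilyl)oxy]heptanal, via secondary ozonide 3 (not isolated)
Conditions: O3, CH2Cl2, −78 °C; then PPh3, −78 → 23 °C
Reagents that add atoms: ozone, [O-][O+]=O
Why: Ozonolysis of the only alkene with reductive work-up gives the methyl ketone and the aldehyde; the silyl ether and the quaternary stereocentre are inert.

Step 3
Reactants: 4 (3S)-6-oxo-3-(propan-2-yl)-3-[(triethylsilyl)oxy]heptanal
Product: 6 (5R)-2-methyl-5-(propan-2-yl)-5-[(triethylsilyl)oxy]cyclopent-1-ene-1-carbaldehyde, via aldol adduct 5 (not isolated)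
Conditions: piperidine, AcOH, PhMe, 80 °C
Reagents that add atoms: none
Why: Amine-mediated intramolecular aldol condensation in which the aldehyde enamine attacks the methyl ketone and water is lost, forming the C1=C5 bond as in the known ring contraction of keto aldehydes from 1-methylcyclohexenes; the C4 descriptor becomes R by priority change only.

Step 4
Reactants: 6 (5R)-2-methyl-5-(propan-2-yl)-5-[(triethylsilyl)oxy]cyclopent-1-ene-1-carbaldehyde; 7 3-bromobut-1-yne
Product: 8 2-methyl-1-{(5R)-2-methyl-5-(propan-2-yl)-5-[(triethylsilyl)oxy]cyclopent-1-en-1-yl}but-3-yn-1-ol (diastereomer mixture at the two new centres)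
Conditions: Zn dust, THF, 0 → 23 °C (Barbier mode)
Reagents that add atoms: 3-bromobut-1-yne (7), CC(Br)C#C
Why: Barbier reaction: zinc inserts into the propargylic bromide to give an allenylzinc bromide, which adds 1,2 to the hindered enal with allylic transposition and forms the C6–C8 bond with methyl and ethynyl on C8; the two new centres become trigonal later, so their configuration is irrelevant.

Step 5
Reactants: 8 2-methyl-1-{(5R)-2-methyl-5-(propan-2-yl)-5-[(triethylsilyl)oxy]cyclopent-1-en-1-yl}but-3-yn-1-ol
Product: 9 (1R)-2-(1-hydroxy-2-methylbut-3-yn-1-yl)-3-methyl-1-(propan-2-yl)cyclopent-2-en-1-ol (diastereomer mixture in the side chain)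
Conditions: Bu4NF, THF, 23 °C
Reagents that add atoms: none
Why: Fluoride cleavage of the tertiary triethylsilyl ether, done here on a robust diol and before the base-sensitive ketone exists; it frees O4 for the silicon bridge.

Step 6
Reactants: 9 (1R)-2-(1-hydroxy-2-methylbut-3-yn-1-yl)-3-methyl-1-(propan-2-yl)cyclopent-2-en-1-ol
Product: 10 1-[(5R)-5-hydroxy-2-methyl-5-(propan-2-yl)cyclopent-1-en-1-yl]-2-methylbut-3-yn-1-one (epimer mixture at C8)
Conditions: Dess–Martin periodinane, NaHCO3, CH2Cl2, 0 °C; used crude
Reagents that add atoms: none
Why: Buffered Dess–Martin oxidation converts only the secondary alcohol (the tertiary one cannot be oxidised); the cold, nearly neutral conditions avoid isomerising the β,γ-alkynyl ketone to the allenyl ketone.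

Step 7
Reactants: 10 1-[(5R)-5-hydroxy-2-methyl-5-(propan-2-yl)cyclopent-1-en-1-yl]-2-methylbut-3-yn-1-one
Product: 11 (4E,7aR)-4-(but-3-yn-2-ylidene)-2,2-di-tert-butyl-5-methyl-7a-(propan-2-yl)-4,6,7,7a-tetrahydrocyclopenta[d][1,3,2]dioxasiline (O6 and O4 bridged by silicon; ethynyl cis to the cyclopentene)
Conditions: KN(SiMe3)2 (2.05 equiv), THF, −78 °C (ketone added to base); then tBu2Si(OTf)2, −78 → 0 °C
Reagents that add atoms: di-tert-butylsilyl bis(trifluoromethanesulfonate), CC(C)(C)[Si](OS(=O)(=O)C(F)(F)F)(OS(=O)(=O)C(F)(F)F)C(C)(C)C
Why: Double deprotonation (O4–H, then the doubly activated C8–H) and O-silylation of both oxygens by the bis(triflate) closes the six-membered silyl enol ether; the substituent on C8 that points toward the C1 methyl can only be the rod-like ethynyl group, so the E enol ether (methyl syn to O6) is expected, and no stereocentre is formed.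

Step 8
Reactants: 11 (4E,7aR)-4-(but-3-yn-2-ylidene)-2,2-di-tert-butyl-5-methyl-7a-(propan-2-yl)-4,6,7,7a-tetrahydrocyclopenta[d][1,3,2]dioxasiline; 12 diiodomethane
Product: 13 (2'R,4S,7aR)-2,2-di-tert-butyl-2'-ethynyl-2',5-dimethyl-7a-(propan-2-yl)-6,7-dihydro-7aH-spiro[cyclopenta[d][1,3,2]dioxasiline-4,1'-cyclopropane] (C6 S and C8 R in target labels; ethynyl cis to the cyclopentene)
Conditions: Et2Zn, CH2I2 (1:2), CH2Cl2, 0 → 23 °C
Reagents that add atoms: diiodomethane (12), ICI
Why: Furukawa-type Simmons–Smith methylenation of a silyl enol ether, the most nucleophilic alkene present (the alkyne and the tetrasubstituted ring alkene are poor acceptors); transfer is stereospecific, so ethynyl and cyclopentenyl stay cis, and with O6 tied to the β-oriented O4 the enol ether face turned toward C4 is screened by the α isopropyl group and the silylene, so CH2 should enter from the C1 side and give the 6S,8R cyclopropane.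

Step 9
Reactants: 13 (2'R,4S,7aR)-2,2-di-tert-butyl-2'-ethynyl-2',5-dimethyl-7a-(propan-2-yl)-6,7-dihydro-7aH-spiro[cyclopenta[d][1,3,2]dioxasiline-4,1'-cyclopropane]
Product: 14 the same spiro compound carrying (E)-2-(4,4,5,5-tetramethyl-1,3,2-dioxaborolan-2-yl)ethenyl in place of ethynyl
Conditions: pinacolborane, Cp2Zr(H)Cl (cat.), Et3N (cat.), CH2Cl2, 23 °C
Reagents that add atoms: pinacolborane, CC1(C)OBOC1(C)C
Why: Zirconium-catalysed syn hydroboration of a terminal alkyne places boron on the terminal carbon (C10) and gives the E alkenylboronate; the hindered tetrasubstituted alkene and the silyl ethers do not react.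

Step 10
Reactants: 14 the (E)-alkenylboronate; 15 4-methoxybenzyl alcohol
Product: 16 (2'R,4S,7aR)-2,2-di-tert-butyl-2'-{(E)-2-[(4-methoxyphenyl)methoxy]ethenyl}-2',5-dimethyl-7a-(propan-2-yl)-6,7-dihydro-7aH-spiro[cyclopenta[d][1,3,2]dioxasiline-4,1'-cyclopropane]
Conditions: Cu(OAc)2, Et3N, 15 (excess), 4 Å molecular sieves, CH2Cl2, air, 23 °C; purified on base-washed silica and kept cold
Reagents that add atoms: 4-methoxybenzyl alcohol (15), COc1ccc(CO)cc1
Why: Chan–Lam-type oxidative coupling of an alkenyl pinacol boronate with an alcohol forms the C10–O bond with retention of the E geometry at ambient temperature, so the cis-divinylcyclopropane is not heated before the key step.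

Step 11
Reactants: 16 the cis-divinylcyclopropane (ring C6–C7–C8; cyclopentenyl C5=C1 on C6; (E)-alkoxyvinyl C9=C10 on C8)
Product: 17 (1S,4R,10R)-4,6-O-(di-tert-butylsilanediyl)-10α-[(4-methoxybenzyl)oxy]dauca-5,8-diene-4β,6-diol (hydroazulene with C5=C6 silyl enol ether bridged to O4; C8=C9 alkene; C10 ether)
Conditions: PhMe (dilute), 90 °C, base-rinsed sealed tube
Reagents that add atoms: none
Why: Concerted [3,3]-sigmatropic shift of a cis-1,2-divinylcyclopropane through the boat array C10=C9–C8···C6–C5=C1, in which the strained C6–C8 bond opens as C1 and C10 bond; the closest known reaction type is the thermal rearrangement of 1-siloxy-1,2-divinylcyclopropanes to the silyl enol ethers of cyclohept-4-enones. The seven-membered ring closes by a pericyclic three-to-seven ring expansion (bonding of the two alkene termini across the cyclopropane), not by an exo or endo nucleophilic closure. C1 is controlled by the 6S,8R cyclopropane: in the boat the cyclopentene must lie under the three-membered ring with C1 toward C7, which presents only the α face of C1 (the face of the C4 isopropyl group, anti to O4) to C10, and the silylene already holds the C5=C1 bond s-cis to C6–C7 in this geometry. C10 is controlled by the E enol ether, whose oxygen stays on the outside of the boat and so ends anti to the C1 methyl (10R). The step needs the concerted shift to outrun homolysis of the doubly allylic C6–C8 bond (one-centre epimerisation) and any 1,3-shift; strain release, the oxygen donor on C6 and the ground-state strain between the C1 methyl and C7 imposed by the bridge should secure this, while the inward-pointing C1 methyl is the retarding factor that sets the temperature.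

Step 12
Reactants: 17 the bridged silyl enol ether
Product: 18 (1S,4R,5R,10R)-4β-hydroxy-10α-[(4-methoxybenzyl)oxy]dauc-8-en-6-one (5α-H; trans-fused)
Conditions: HF·pyridine, pyridine, THF, 0 → 23 °C; used directly
Reagents that add atoms: none
Why: Fluoride-mediated cleavage of a silyl enol ether with C-protonation at C5; fluoride is used and not aqueous acid so that no silanol forms on the β face to hand over a proton, the β face of C5 is screened by the C1 methyl and by the di-tert-butylsilyl group still attached to O4, and as long as the bridge holds C6 is drawn toward O4 as C5 pyramidalises, so the proton should enter from α; the buffered, non-basic medium avoids conjugation of the β,γ-alkene and elimination of the β-hydroxyl.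

Step 13
Reactants: 18 the β-hydroxy ketone
Product: 19 (1S,4R,5S,6S,10R)-10α-[(4-methoxybenzyl)oxy]dauc-8-ene-4β,6α-diol
Conditions: Me4NBH(OAc)3, AcOH, MeCN, −30 °C
Reagents that add atoms: none
Why: Evans–Saksena reduction: the C4 hydroxyl exchanges onto boron and hydride is delivered intramolecularly through a six-membered chair to the β face of C6, giving the 6α alcohol, whereas an external hydride would come from the α face; the acidic, cold medium leaves the β,γ-alkene and the benzylic ether alone.

Step 14
Reactants: 19 the 4β,6α-diol; 20 3,4-dimethoxybenzoyl chloride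
Product: 21 (1S,4R,5S,6S,10R)-4β-hydroxy-10α-[(4-methoxybenzyl)oxy]dauc-8-en-6α-yl 3,4-dimethoxybenzoate
Conditions: DMAP, Et3N, CH2Cl2, 23 °C
Reagents that add atoms: 3,4-dimethoxybenzoyl chloride (20), COc1ccc(C(=O)Cl)cc1OC
Why: DMAP-catalysed acylation of the only secondary hydroxyl; the tertiary C4 hydroxyl between two substituted carbons does not acylate under these conditions and O10 is still protected.

Step 15
Reactants: 21 the C6 ester with O10 as 4-methoxybenzyl ether
Product: 22 (1S,4R,5S,6S,10R)-4β,10α-dihydroxydauc-8-en-6α-yl 3,4-dimethoxybenzoate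
Conditions: DDQ, CH2Cl2, pH 7 buffer, 0 °C
Reagents that add atoms: none
Why: Oxidative cleavage of the 4-methoxybenzyl ether by DDQ via the benzylic oxocarbenium ion; the acyl-deactivated dimethoxyarene and the trisubstituted alkene are not oxidised at this temperature, and short contact limits oxidation of the new allylic alcohol.

Step 16
Reactants: 22 the C10 alcohol; 23 (Z)-2-methylbut-2-enoic acid (angelic acid)
Product: 24 (1S,4R,5S,6S,10R)-4β-hydroxy-10α-{[(Z)-2-methylbut-2-enoyl]oxy}dauc-8-en-6α-yl 3,4-dimethoxybenzoate (the target)
Conditions: 2,4,6-trichlorobenzoyl chloride, Et3N, PhMe, 23 °C; then 22, 75 °C (no DMAP)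
Reagents that add atoms: (Z)-2-methylbut-2-enoic acid (23), C/C=C(/C)C(=O)O
Why: Yamaguchi-type esterification through the mixed trichlorobenzoic anhydride, which is attacked at the less hindered unsaturated acyl carbon; leaving out nucleophilic catalysts suppresses Z-to-E isomerisation through conjugate addition, and the tertiary hydroxyl stays free.

## Compound list

1 | (S)-terpinen-4-ol, (1S)-4-methyl-1-(propan-2-yl)cyclohex-3-en-1-ol | CC1=CC[C@](O)(C(C)C)CC1 | starting material
2 | (S)-triethyl{[4-methyl-1-(propan-2-yl)cyclohex-3-en-1-yl]oxy}silane | CC1=CC[C@](O[Si](CC)(CC)CC)(C(C)C)CC1 | intermediate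
3 | secondary ozonide of 2, 1-methyl-4-(propan-2-yl)-4-[(triethylsilyl)oxy]-7,8,9-trioxabicyclo[4.2.1]nonane (bridgehead mixture) | CC12CC[C@@](O[Si](CC)(CC)CC)(C(C)C)CC(OO1)O2 | intermediate (not isolated)
4 | (3S)-6-oxo-3-(propan-2-yl)-3-[(triethylsilyl)oxy]heptanal | O=CC[C@](O[Si](CC)(CC)CC)(C(C)C)CCC(C)=O | intermediate
5 | aldol adduct, 2-hydroxy-2-methyl-5-(propan-2-yl)-5-[(triethylsilyl)oxy]cyclopentane-1-carbaldehyde (mixture at the two new centres) | O=CC1C(C)(O)CC[C@@]1(O[Si](CC)(CC)CC)C(C)C | intermediate (not isolated)
6 | (5R)-2-methyl-5-(propan-2-yl)-5-[(triethylsilyl)oxy]cyclopent-1-ene-1-carbaldehyde | O=CC1=C(C)CC[C@@]1(O[Si](CC)(CC)CC)C(C)C | intermediate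
7 | 3-bromobut-1-yne (racemic) | CC(Br)C#C | starting material
8 | 2-methyl-1-{(5R)-2-methyl-5-(propan-2-yl)-5-[(triethylsilyl)oxy]cyclopent-1-en-1-yl}but-3-yn-1-ol (diastereomer mixture) | C#CC(C)C(O)C1=C(C)CC[C@@]1(O[Si](CC)(CC)CC)C(C)C | intermediate
9 | (1R)-2-(1-hydroxy-2-methylbut-3-yn-1-yl)-3-methyl-1-(propan-2-yl)cyclopent-2-en-1-ol (diastereomer mixture) | C#CC(C)C(O)C1=C(C)CC[C@@]1(O)C(C)C | intermediate
10 | 1-[(5R)-5-hydroxy-2-methyl-5-(propan-2-yl)cyclopent-1-en-1-yl]-2-methylbut-3-yn-1-one (epimer mixture) | C#CC(C)C(=O)C1=C(C)CC[C@@]1(O)C(C)C | intermediate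
11 | (4E,7aR)-4-(but-3-yn-2-ylidene)-2,2-di-tert-butyl-5-methyl-7a-(propan-2-yl)-4,6,7,7a-tetrahydrocyclopenta[d][1,3,2]dioxasiline | C#C/C(C)=C1/O[Si](C(C)(C)C)(C(C)(C)C)O[C@@]2(C(C)C)CCC(C)=C12 | intermediate
12 | diiodomethane | ICI | starting material
13 | (2'R,4S,7aR)-2,2-di-tert-butyl-2'-ethynyl-2',5-dimethyl-7a-(propan-2-yl)-6,7-dihydro-7aH-spiro[cyclopenta[d][1,3,2]dioxasiline-4,1'-cyclopropane] | C#C[C@@]1(C)C[C@]12O[Si](C(C)(C)C)(C(C)(C)C)O[C@@]3(C(C)C)CCC(C)=C23 | intermediate
14 | (2'R,4S,7aR)-2,2-di-tert-butyl-2',5-dimethyl-7a-(propan-2-yl)-2'-[(E)-2-(4,4,5,5-tetramethyl-1,3,2-dioxaborolan-2-yl)ethenyl]-6,7-dihydro-7aH-spiro[cyclopenta[d][1,3,2]dioxasiline-4,1'-cyclopropane] | CC1(C)OB(/C=C/[C@@]2(C)C[C@]23O[Si](C(C)(C)C)(C(C)(C)C)O[C@@]4(C(C)C)CCC(C)=C34)OC1(C)C | intermediate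
15 | 4-methoxybenzyl alcohol | COc1ccc(CO)cc1 | starting material
16 | (2'R,4S,7aR)-2,2-di-tert-butyl-2'-{(E)-2-[(4-methoxyphenyl)methoxy]ethenyl}-2',5-dimethyl-7a-(propan-2-yl)-6,7-dihydro-7aH-spiro[cyclopenta[d][1,3,2]dioxasiline-4,1'-cyclopropane] (key-step precursor) | COc1ccc(CO/C=C/[C@@]2(C)C[C@]23O[Si](C(C)(C)C)(C(C)(C)C)O[C@@]4(C(C)C)CCC(C)=C34)cc1 | intermediate
17 | (1S,4R,10R)-4,6-O-(di-tert-butylsilanediyl)-10α-[(4-methoxybenzyl)oxy]dauca-5,8-diene-4β,6-diol (key-step product) | COc1ccc(CO[C@@H]2C=C(C)CC3=C4[C@]2(C)CC[C@]4(C(C)C)O[Si](C(C)(C)C)(C(C)(C)C)O3)cc1 | intermediate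
18 | (1S,4R,5R,10R)-4β-hydroxy-10α-[(4-methoxybenzyl)oxy]dauc-8-en-6-one | COc1ccc(CO[C@@H]2C=C(C)CC(=O)[C@@H]3[C@]2(C)CC[C@@]3(O)C(C)C)cc1 | intermediate
19 | (1S,4R,5S,6S,10R)-10α-[(4-methoxybenzyl)oxy]dauc-8-ene-4β,6α-diol | COc1ccc(CO[C@@H]2C=C(C)C[C@H](O)[C@@H]3[C@]2(C)CC[C@@]3(O)C(C)C)cc1 | intermediate
20 | 3,4-dimethoxybenzoyl chloride | COc1ccc(C(=O)Cl)cc1OC | starting material
21 | (1S,4R,5S,6S,10R)-4β-hydroxy-10α-[(4-methoxybenzyl)oxy]dauc-8-en-6α-yl 3,4-dimethoxybenzoate | COc1ccc(CO[C@@H]2C=C(C)C[C@H](OC(=O)c3ccc(OC)c(OC)c3)[C@@H]4[C@]2(C)CC[C@@]4(O)C(C)C)cc1 | intermediate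
22 | (1S,4R,5S,6S,10R)-4β,10α-dihydroxydauc-8-en-6α-yl 3,4-dimethoxybenzoate | O[C@@H]1C=C(C)C[C@H](OC(=O)c2ccc(OC)c(OC)c2)[C@@H]3[C@]1(C)CC[C@@]3(O)C(C)C | intermediate
23 | (Z)-2-methylbut-2-enoic acid (angelic acid) | C/C=C(/C)C(=O)O | starting material
24 | (1S,4R,5S,6S,10R)-4β-hydroxy-10α-{[(Z)-2-methylbut-2-enoyl]oxy}dauc-8-en-6α-yl 3,4-dimethoxybenzoate (CNP0142353.1) | C/C=C(/C)C(=O)O[C@@H]1C=C(C)C[C@H](OC(=O)c2ccc(OC)c(OC)c2)[C@@H]2[C@]1(C)CC[C@@]2(O)C(C)C | target

## Step count and least certain steps

Total step count: 16. Longest linear sequence: 16 steps (1 → 24); 7, 12, 15, 20 and 23 enter as purchased reagents.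

**Step 11 (key step).** The inward-pointing C1 methyl slows the concerted shift. Homolysis of the doubly allylic C6–C8 bond may then compete, causing one-centre epimerisation to a cyclopropane that the bridge holds in an unreactive geometry, or a formal 1,3-shift. Fallback: run the rearrangement as its oxy-anion variant. Setting out from 16, one equivalent of Bu4NF in THF at −40 → 0 °C cleaves the more labile cyclopropyl O–Si bond and gives the cis-1,2-dialkenylcyclopropanol F1 (as its alkoxide). Cyclopropanols of this type undergo the same [3,3] shift far below ambient temperature. The resulting enolate is protonated and the remaining O4–Si bond is cleaved with HF·pyridine in the same flask, so the route is rejoined at 18.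

**Step 7.** Closure of the strained bridged enol ether may lose to intermolecular silylation, and the β,γ-alkynyl ketone may isomerise to the allenyl ketone, which O4 can trap by conjugate addition. Fallback: give up the bridge and use two separate silyl ethers. Setting out from 10, KN(SiMe3)2 and two equivalents of tBuMe2SiOTf give the bis-silyl dienyne F2. Et2Zn/CH2I2 gives the cyclopropane F3; here methylene delivery is not directed, so the 6S,8R diastereomer is separated. Zirconium-catalysed hydroboration gives the alkenylboronate F4, and copper coupling with 15 gives the enol ether F5. Heating gives the cycloheptadiene F6, and HF·pyridine cleaves both silyl groups to rejoin the route at 18 (with the C5 protonation then under steric control only).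

**Step 10.** Oxidative C–O coupling of a hindered alkenylboronate with a non-volatile alcohol may be slow, so that protodeboronation or premature rearrangement of 14 takes over. Fallback: an Ullmann-type coupling of an alkenyl iodide. Setting out from 13, hydrozirconation with Cp2Zr(H)Cl and iodination give the (E)-alkenyl iodide F7. Coupling with 15 (CuI, 3,4,7,8-tetramethyl-1,10-phenanthroline, Cs2CO3, PhMe, 80 °C) returns to the route at 16; at that temperature 16 may already pass on to 17.

**Step 12.** Proton delivery to the β face of C5 would give the cis-fused ketone. This cannot be corrected by base, because the β,γ-alkene would conjugate and the β-hydroxy ketone would eliminate. Fallback: do not rely on one pass. The epimers are separated, and the cis-fused 5-epi ketone F8 is returned to 17 with tBu2Si(OTf)2 and Et3N at low temperature. This re-closure is regiospecific, because the bridge to O4 can form only through the C5 enol, so C7 is never enolised. The cleavage is then repeated until the material has been converted to 18.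

**Step 16.** Acylation of the hindered, neopentylic C10 hydroxyl may need forcing, and the Z acyl group may then isomerise to the E ester. Fallback: build the Z alkene on the ester. Setting out from 22, esterification with 2-[bis(2,2,2-trifluoroethoxy)phosphoryl]propanoic acid (carbodiimide, DMAP) gives the phosphonopropanoate F9. Still–Gennari olefination with acetaldehyde (KN(SiMe3)2, 18-crown-6, THF, −78 °C) then forms the Z trisubstituted alkene and returns to the route at 24.

## Further compounds

F1 | step 11 | (1S,2R)-1-[(5R)-5-{[di-tert-butyl(fluoro)silyl]oxy}-2-methyl-5-(propan-2-yl)cyclopent-1-en-1-yl]-2-{(E)-2-[(4-methoxyphenyl)methoxy]ethenyl}-2-methylcyclopropan-1-ol | COc1ccc(CO/C=C/[C@@]2(C)C[C@@]2(O)C3=C(C)CC[C@@]3(O[Si](F)(C(C)(C)C)C(C)(C)C)C(C)C)cc1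
F2 | step 7 | (E)-bis-silyl dienyne, tert-butyl{[(5R)... 1-(1-{[tert-butyl(dimethyl)silyl]oxy}-2-methylbut-1-en-3-yn-1-yl)-2-methyl-5-(propan-2-yl)cyclopent-1-en-5-yl]oxy}dimethylsilane (ethynyl cis to the ring) | C#C/C(C)=C(/O[Si](C)(C)C(C)(C)C)C1=C(C)CC[C@@]1(O[Si](C)(C)C(C)(C)C)C(C)C
F3 | step 7 | (1S,2R)-1-(tert-butyldimethylsilyloxy)-1-[(5R)-5-(tert-butyldimethylsilyloxy)-2-methyl-5-(propan-2-yl)cyclopent-1-en-1-yl]-2-ethynyl-2-methylcyclopropane | C#C[C@@]1(C)C[C@@]1(O[Si](C)(C)C(C)(C)C)C2=C(C)CC[C@@]2(O[Si](C)(C)C(C)(C)C)C(C)C
F4 | step 7 | the same cyclopropane with (E)-2-(4,4,5,5-tetramethyl-1,3,2-dioxaborolan-2-yl)ethenyl in place of ethynyl | CC1(C)OB(/C=C/[C@@]2(C)C[C@@]2(O[Si](C)(C)C(C)(C)C)C3=C(C)CC[C@@]3(O[Si](C)(C)C(C)(C)C)C(C)C)OC1(C)C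
F5 | step 7 | the same cyclopropane with (E)-2-[(4-methoxyphenyl)methoxy]ethenyl in place of ethynyl | COc1ccc(CO/C=C/[C@@]2(C)C[C@@]2(O[Si](C)(C)C(C)(C)C)C3=C(C)CC[C@@]3(O[Si](C)(C)C(C)(C)C)C(C)C)cc1
F6 | step 7 | (1S,4R,10R)-4β,6-bis(tert-butyldimethylsilyloxy)-10α-[(4-methoxybenzyl)oxy]dauca-5,8-diene | COc1ccc(CO[C@@H]2C=C(C)CC(O[Si](C)(C)C(C)(C)C)=C3[C@]2(C)CC[C@@]3(O[Si](C)(C)C(C)(C)C)C(C)C)cc1
F7 | step 10 | (2'R,4S,7aR)-2,2-di-tert-butyl-2'-[(E)-2-iodoethenyl]-2',5-dimethyl-7a-(propan-2-yl)-6,7-dihydro-7aH-spiro[cyclopenta[d][1,3,2]dioxasiline-4,1'-cyclopropane] | I/C=C/[C@@]1(C)C[C@]12O[Si](C(C)(C)C)(C(C)(C)C)O[C@@]3(C(C)C)CCC(C)=C23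
F8 | step 12 | 5-epi-18, (1S,4R,5S,10R)-4β-hydroxy-10α-[(4-methoxybenzyl)oxy]dauc-8-en-6-one (5β-H; cis-fused) | COc1ccc(CO[C@@H]2C=C(C)CC(=O)[C@H]3[C@]2(C)CC[C@@]3(O)C(C)C)cc1
F9 | step 16 | (1S,4R,5S,6S,10R)-10α-({2-[bis(2,2,2-trifluoroethoxy)phosphoryl]propanoyl}oxy)-4β-hydroxydauc-8-en-6α-yl 3,4-dimethoxybenzoate | CC(C(=O)O[C@@H]1C=C(C)C[C@H](OC(=O)c2ccc(OC)c(OC)c2)[C@@H]3[C@]1(C)CC[C@@]3(O)C(C)C)P(=O)(OCC(F)(F)F)OCC(F)(F)F
A1 | alternative 1 | trans-fused 4β-hydroxy-4α-isopropyl-1β-methylhydroazulen-6-one with C10 as ethylene ketal | C12(OCCO1)CCCC(=O)[C@@H]3[C@]2(C)CC[C@@]3(O)C(C)C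
A2 | alternative 2 | cyclopentanone with C1 (methyl and 4-methoxybenzyloxymethyl), C5 and C6 set, carrying the (Z)-1-hydroxy-4-iodo-3-methylbut-3-enyl chain | I/C=C(/C)C[C@H](O)[C@H]1C(=O)CC[C@]1(C)COCc2ccc(OC)cc2
A3 | alternative 3 | 10α-(tert-butyldimethylsilyloxy)-6α-(methoxymethoxy)dauc-8-en-4β-ol | CC(C)(C)[Si](C)(C)O[C@@H]1C=C(C)C[C@H](OCOC)[C@@H]2[C@]1(C)CC[C@@]2(O)C(C)C
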